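The central 1,4-benzoquinone ring is hexasubstituted in the order O, aryl, O, O, aryl, O, so each ring C=O carbon is bonded to an acyloxy-bearing ring carbon. The route closes the ring across one such C(=O)–C(O-acyl) pair. A squarate-derived 4-hydroxy-4-(1-aryl-2-benzyloxyvinyl)cyclobutenone is heated, ring-opens to a dienylketene and 6π-electrocyclises, the ketene carbon bonding to the oxygenated vinyl terminus. Tautomerisation gives the fully substituted hydroquinone in one operation from any isomer of the precursor. Hydrogenolysis and air oxidation give bis-silyl atromentin, which is acylated at both ends with (2Z,4S,5S)-4,5-epoxyhex-2-enoate (Sharpless epoxidation, Still–Gennari olefination) and desilylated.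

Key step: step 6

Assumption: enol ethers 8 and 10 and carbinol 12 are carried as isomer mixtures (SMILES without alkene or carbinol descriptors), because these elements are erased in step 6. Ar = 4-(tert-butyldimethylsilyloxy)phenyl.

Step 1
Reactants: 1 squaric acid
Product: 2 dibenzyl squarate
Conditions: BnOH (4 equiv), toluene, reflux, Dean–Stark
Reagents that add atoms: benzyl alcohol, OCc1ccccc1
Why: Azeotropic Fischer-type esterification of the strongly acidic vinylogous diacid with a primary alcohol is the standard entry to dialkyl squarates and should give the diester.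

Step 2
Reactants: 3 (4-bromophenoxy)(tert-butyl)dimethylsilane; 2 dibenzyl squarate
Product: 6 3-(benzyloxy)-4-Ar-cyclobut-3-ene-1,2-dione, via aryllithium 4 (not isolated), via lithium alkoxide adduct 5 (not isolated)
Conditions: 3, n-BuLi, THF, −78 °C; add to 2, THF, −78 °C; then (CF3CO)2O, −78 °C → rt
Reagents that add atoms: none
Why: Bromine–lithium exchange, 1,2-addition of the aryllithium to one squarate carbonyl and anhydride-induced ionisation of the carbinol with loss of one benzyl group (squarate-to-cyclobutenedione transposition) should give the 3-alkoxy-4-arylcyclobutenedione.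

Step 3
Reactants: 7 4-(tert-butyldimethylsilyloxy)benzaldehyde
Product: 8 1-[2-(benzyloxy)ethenyl]-4-(tert-butyldimethylsilyloxy)benzene (E/Z mixture)
Conditions: BnOCH2PPh3Cl, NaN(SiMe3)2, THF, 0 °C; then 7, 0 °C → rt
Reagents that add atoms: (benzyloxymethyl)triphenylphosphonium chloride, [Cl-].C(OCc1ccccc1)[P+](c1ccccc1)(c1ccccc1)c1ccccc1
Why: Wittig alkoxymethylenation of an aromatic aldehyde with the non-stabilised alkoxymethyl ylide should give the enol ether, whose E/Z ratio is irrelevant here.

Step 4
Reactants: 8 enol ether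
Product: 10 1-[2-(benzyloxy)-1-bromoethenyl]-4-(tert-butyldimethylsilyloxy)benzene (E/Z mixture), via dibromide 9 (not isolated)
Conditions: Br2, CH2Cl2, −78 °C; then DBU, −78 °C → rt
Reagents that add atoms: bromine, BrBr
Why: Bromine addition to the electron-rich enol ether followed by dehydrobromination, in which the labile α-bromo ether bromide leaves and the benzylic hydrogen is removed (the bromination–elimination route to 2-bromovinyl ethers), should leave bromine on the aryl-bearing carbon.

Step 5
Reactants: 10 bromo enol ether; 6 cyclobutenedione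
Product: 12 3-(benzyloxy)-4-[2-(benzyloxy)-1-Ar-ethenyl]-4-hydroxy-2-Ar-cyclobut-2-en-1-one (racemic; mixed alkene geometry), via vinyllithium 11 (not isolated)
Conditions: 10, t-BuLi (2 equiv), THF, −78 °C; then 6, THF, −78 °C; aq NH4Cl
Reagents that add atoms: none
Why: Bromine–lithium exchange and 1,2-addition of the β-alkoxyvinyllithium to the ketone-like carbonyl of 6 (the one next to the benzyloxy-bearing carbon, the other being a deactivated vinylogous ester) follows the known regiochemistry of organolithium additions to 3-alkoxycyclobutenediones; the new carbinol centre is racemic and is destroyed in step 6.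

Step 6
Reactants: 12 4-alkenyl-4-hydroxycyclobutenone
Product: 15 2,5-bis(benzyloxy)-3,6-bis-Ar-benzene-1,4-diol, via dienylketene 13 (not isolated), via cyclohexadienone 14 (not isolated)
Conditions: toluene (degassed), 110 °C, argon
Reagents that add atoms: none
Why: Heating opens the cyclobutenone by conrotatory 4π ring opening of the C(=O)–C(OH) bond, the hydroxyl donor rotating outward so that the alkoxyvinyl group sits cis to the ketene in 13; the electrophilic ketene carbon then bonds to the electron-rich benzyloxy-bearing vinyl carbon in a thermal disrotatory 6π electrocyclisation, and enolisation of dienone 14 gives the arene. The closest known reaction type is the thermal ring expansion of 4-alkenyl-4-hydroxycyclobutenones to hydroquinones used in squarate-based quinone synthesis. The six-membered carbocycle is closed by 6π electrocyclisation of a 1,3,5-hexatriene (ketene C=C, enol C=C, enol ether C=C), a pericyclic closure outside the exo/endo classification. No stereocentre is set: the sp3 carbon of 14, the carbinol centre of 12 and the enol ether geometry all vanish on aromatisation, so every isomer of 12 should converge on 15. The step needs inward rotation of the alkenyl group and the O/aryl/O/O/aryl/O order around the ring; the first is secured by the outward preference of the hydroxyl, the second was fixed by the regioselective 1,2-addition of step 5. Exclusion of air keeps the hydroquinone from oxidising before step 7.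

Step 7
Reactants: 15 hydroquinone dibenzyl ether
Product: 17 2,5-dihydroxy-3,6-bis-Ar-1,4-benzoquinone (bis-silyl atromentin), via tetrol 16 (not isolated)
Conditions: H2 (1 atm), Pd/C, EtOAc, rt; filter; then air, rt
Reagents that add atoms: none
Why: Hydrogenolysis of the two aryl benzyl ethers should leave the silyl ethers untouched and give a 1,2,4,5-tetrahydroxybenzene that autoxidises to the 2,5-dihydroxy-1,4-benzoquinone.

Step 8
Reactants: 18 (E)-but-2-en-1-ol
Product: 19 [(2S,3S)-3-methyloxiran-2-yl]methanol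
Conditions: t-BuOOH, Ti(OiPr)4 (cat.), L-(+)-diisopropyl tartrate (cat.), 4 Å MS, CH2Cl2, −20 °C
Reagents that add atoms: tert-butyl hydroperoxide, CC(C)(C)OO
Why: Sharpless asymmetric epoxidation of the (E)-allylic alcohol with the L-(+)-tartrate ligand should set both epoxide centres as (2S,3S), the trans relationship following from the E alkene.

Step 9
Reactants: 19 epoxy alcohol
Product: 21 methyl (2Z)-3-[(2S,3S)-3-methyloxiran-2-yl]prop-2-enoate, via epoxy aldehyde 20 (not isolated)
Conditions: Dess–Martin periodinane, pyridine, CH2Cl2, 0 °C; silica plug; then (CF3CH2O)2P(O)CH2CO2Me, KN(SiMe3)2, 18-crown-6, THF, −78 °C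
Reagents that add atoms: methyl bis(2,2,2-trifluoroethyl)phosphonoacetate, COC(=O)CP(=O)(OCC(F)(F)F)OCC(F)(F)F
Why: Dess–Martin oxidation should give the volatile epoxy aldehyde without epimerisation, and Still–Gennari olefination with the dissociated potassium phosphonate sets the Z alkene under kinetic control while the epoxide centres stay untouched.

Step 10
Reactants: 21 methyl ester
Product: 22 potassium (2Z)-3-[(2S,3S)-3-methyloxiran-2-yl]prop-2-enoate
Conditions: KOSiMe3, Et2O, rt; filter
Reagents that add atoms: potassium trimethylsilanolate, C[Si](C)(C)[O-].[K+]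
Why: Anhydrous silanolate cleavage of the methyl ester should give the carboxylate salt directly, so the free Z-epoxy acid, which would lactonise onto the epoxide, is never formed.

Step 11
Reactants: 17 bis-silyl atromentin; 22 potassium carboxylate (2.4 equiv)
Product: 24 3,6-bis-Ar-2,5-bis{[(2Z)-3-((2S,3S)-3-methyloxiran-2-yl)prop-2-enoyl]oxy}-1,4-benzoquinone, via mixed anhydride 23 (not isolated)
Conditions: 22, 2,4,6-trichlorobenzoyl chloride, THF, 0 °C; then 17, Et3N, DMAP (cat.), toluene, −20 → 0 °C
Reagents that add atoms: none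
Why: In this Yamaguchi esterification the mixed anhydride should acylate both acidic enolic hydroxyls of the dihydroxyquinone at its unhindered enoyl carbonyl, while the phenols stay silylated and the low temperature preserves the Z alkene and the epoxide.

Step 12
Reactants: 24 bis-silyl diester
Product: 25 target, 3,6-bis(4-hydroxyphenyl)-2,5-bis{[(2Z)-3-((2S,3S)-3-methyloxiran-2-yl)prop-2-enoyl]oxy}-1,4-benzoquinone
Conditions: Et3N·3HF, THF, 0 °C → rt
Reagents that add atoms: none
Why: Fluoride cleavage of the two aryl silyl ethers under nearly neutral buffered conditions (silyl ether deprotection) should spare the vinyl epoxides, the Z-enoates and the activated enol esters.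

Compound list
1 | squaric acid (3,4-dihydroxycyclobut-3-ene-1,2-dione) | OC1=C(O)C(=O)C1=O | starting material
2 | dibenzyl squarate (3,4-bis(benzyloxy)cyclobut-3-ene-1,2-dione) | O=C1C(=O)C(OCc2ccccc2)=C1OCc1ccccc1 | intermediate
3 | (4-bromophenoxy)(tert-butyl)dimethylsilane | CC(C)(C)[Si](C)(C)Oc1ccc(Br)cc1 | starting material
4 | [4-(tert-butyldimethylsilyloxy)phenyl]lithium | [Li]c1ccc(O[Si](C)(C)C(C)(C)C)cc1 | intermediate
5 | lithium 2,3-bis(benzyloxy)-1-[4-(tert-butyldimethylsilyloxy)phenyl]-4-oxocyclobut-2-en-1-olate (racemic) | [Li+].[O-]C1(c2ccc(O[Si](C)(C)C(C)(C)C)cc2)C(OCc2ccccc2)=C(OCc2ccccc2)C1=O | intermediate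
6 | 3-(benzyloxy)-4-[4-(tert-butyldimethylsilyloxy)phenyl]cyclobut-3-ene-1,2-dione | O=C1C(=O)C(OCc2ccccc2)=C1c1ccc(O[Si](C)(C)C(C)(C)C)cc1 | intermediate
7 | 4-(tert-butyldimethylsilyloxy)benzaldehyde | CC(C)(C)[Si](C)(C)Oc1ccc(C=O)cc1 | starting material
8 | 1-[2-(benzyloxy)ethenyl]-4-(tert-butyldimethylsilyloxy)benzene (E/Z mixture) | CC(C)(C)[Si](C)(C)Oc1ccc(C=COCc2ccccc2)cc1 | intermediate
9 | 1-[2-(benzyloxy)-1,2-dibromoethyl]-4-(tert-butyldimethylsilyloxy)benzene (diastereomer mixture) | CC(C)(C)[Si](C)(C)Oc1ccc(C(Br)C(Br)OCc2ccccc2)cc1 | intermediate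
10 | 1-[2-(benzyloxy)-1-bromoethenyl]-4-(tert-butyldimethylsilyloxy)benzene (E/Z mixture) | CC(C)(C)[Si](C)(C)Oc1ccc(C(Br)=COCc2ccccc2)cc1 | intermediate
11 | {2-(benzyloxy)-1-[4-(tert-butyldimethylsilyloxy)phenyl]ethenyl}lithium | CC(C)(C)[Si](C)(C)Oc1ccc(C([Li])=COCc2ccccc2)cc1 | intermediate
12 | 3-(benzyloxy)-4-{2-(benzyloxy)-1-[4-(tert-butyldimethylsilyloxy)phenyl]ethenyl}-4-hydroxy-2-[4-(tert-butyldimethylsilyloxy)phenyl]cyclobut-2-en-1-one (racemic, mixed alkene geometry) | CC(C)(C)[Si](C)(C)Oc1ccc(cc1)C(=COCc1ccccc1)C1(O)C(OCc2ccccc2)=C(C1=O)c1ccc(O[Si](C)(C)C(C)(C)C)cc1 | intermediate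
13 | dienylketene O=C=C(Ar)–C(OBn)=C(OH)–C(Ar)=CH(OBn), ketenyl and alkenyl groups cis on the central C=C | O=C=C(c1ccc(O[Si](C)(C)C(C)(C)C)cc1)/C(OCc1ccccc1)=C(/O)C(=COCc1ccccc1)c1ccc(O[Si](C)(C)C(C)(C)C)cc1 | intermediate
14 | 3,6-bis(benzyloxy)-4-hydroxy-2,5-bis[4-(tert-butyldimethylsilyloxy)phenyl]cyclohexa-2,4-dien-1-one (racemic) | O=C1C(c2ccc(O[Si](C)(C)C(C)(C)C)cc2)=C(OCc2ccccc2)C(O)=C(c2ccc(O[Si](C)(C)C(C)(C)C)cc2)C1OCc1ccccc1 | intermediate
15 | 2,5-bis(benzyloxy)-3,6-bis[4-(tert-butyldimethylsilyloxy)phenyl]benzene-1,4-diol | Oc1c(-c2ccc(O[Si](C)(C)C(C)(C)C)cc2)c(OCc2ccccc2)c(O)c(-c2ccc(O[Si](C)(C)C(C)(C)C)cc2)c1OCc1ccccc1 | intermediate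
16 | 3,6-bis[4-(tert-butyldimethylsilyloxy)phenyl]benzene-1,2,4,5-tetrol | Oc1c(O)c(-c2ccc(O[Si](C)(C)C(C)(C)C)cc2)c(O)c(O)c1-c1ccc(O[Si](C)(C)C(C)(C)C)cc1 | intermediate
17 | 2,5-dihydroxy-3,6-bis[4-(tert-butyldimethylsilyloxy)phenyl]-1,4-benzoquinone (bis-silyl atromentin) | O=C1C(O)=C(c2ccc(O[Si](C)(C)C(C)(C)C)cc2)C(=O)C(O)=C1c1ccc(O[Si](C)(C)C(C)(C)C)cc1 | intermediate
18 | (E)-but-2-en-1-ol (trans-crotyl alcohol) | C/C=C/CO | starting material
19 | [(2S,3S)-3-methyloxiran-2-yl]methanol | C[C@@H]1O[C@H]1CO | intermediate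
20 | (2R,3S)-3-methyloxirane-2-carbaldehyde | C[C@@H]1O[C@H]1C=O | intermediate
21 | methyl (2Z)-3-[(2S,3S)-3-methyloxiran-2-yl]prop-2-enoate | C[C@@H]1O[C@H]1/C=C\C(=O)OC | intermediate
22 | potassium (2Z)-3-[(2S,3S)-3-methyloxiran-2-yl]prop-2-enoate | C[C@@H]1O[C@H]1/C=C\C(=O)[O-].[K+] | intermediate
23 | (2Z)-3-[(2S,3S)-3-methyloxiran-2-yl]prop-2-enoic 2,4,6-trichlorobenzoic anhydride | C[C@@H]1O[C@H]1/C=C\C(=O)OC(=O)c1c(Cl)cc(Cl)cc1Cl | intermediate
24 | 3,6-bis[4-(tert-butyldimethylsilyloxy)phenyl]-2,5-bis{[(2Z)-3-((2S,3S)-3-methyloxiran-2-yl)prop-2-enoyl]oxy}-1,4-benzoquinone | C[C@@H]1O[C@H]1/C=C\C(=O)OC1=C(c2ccc(O[Si](C)(C)C(C)(C)C)cc2)C(=O)C(OC(=O)/C=C\[C@@H]2O[C@H]2C)=C(c2ccc(O[Si](C)(C)C(C)(C)C)cc2)C1=O | intermediate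
25 | 3,6-bis(4-hydroxyphenyl)-2,5-bis{[(2Z)-3-((2S,3S)-3-methyloxiran-2-yl)prop-2-enoyl]oxy}-1,4-benzoquinone | C[C@@H]1O[C@H]1/C=C\C(=O)OC1=C(c2ccc(O)cc2)C(=O)C(OC(=O)/C=C\[C@@H]2O[C@H]2C)=C(c2ccc(O)cc2)C1=O | target

Total step count: 12. Longest linear sequence: 7 steps (steps 1, 2, 5, 6, 7, 11, 12).

Steps most likely to fail

Step 6. The ketene may be intercepted by the free hydroxyl (lactonisation to a furanone after inward rotation of OH), or may decompose faster than the crowded triene closes. The fallback sets out from 12 and comes back at 15. Carbinol 12 is silylated (N-(trimethylsilyl)imidazole, CH2Cl2, rt) to the 4-(trimethylsilyloxy)cyclobutenone F1, in which the ketene cannot be trapped by a hydroxyl. Heating (toluene, 110 °C) should then give the hydroquinone mono(trimethylsilyl) ether F2. Mild methanolysis of the aryl trimethylsilyl ether (citric acid, MeOH, 0 °C) returns 15.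

Step 11. The activated acyl group may be attacked by its own epoxide oxygen, the Z alkene may isomerise through reversible conjugate addition of DMAP, or the delocalised quinone enolate may acylate too slowly. The fallback sets out from 17 and comes back at 24 with the polarity reversed. Compound 17 is converted with oxalyl chloride and catalytic DMF (CH2Cl2, 0 °C) into the bis(vinylogous acid chloride) 2,5-dichloro-3,6-bis[4-(tert-butyldimethylsilyloxy)phenyl]-1,4-benzoquinone F3. Both chlorides are then displaced by carboxylate 22 (18-crown-6, MeCN, 0 °C) by addition–elimination, so the epoxy acid acts only as a nucleophile and is never activated.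

Step 12. Acyl transfer from the activated enol esters to the liberated phenols, or fluoride attack on the esters or epoxides, may erode the product during desilylation. The fallback sets out from 17 and comes back at 25. Compound 17 is desilylated first (Et3N·3HF, THF, rt) to atromentin F4. Its two enolic hydroxyls are far more acidic than its phenols, so with two equivalents of Et3N and no DMAP (THF/DMF, −20 °C) only the quinone oxygens are ionised. These should be acylated by mixed anhydride 23 to give 25 directly, with no deprotection after the esters are in place.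

Further compounds
F1 | step 6 | 3-(benzyloxy)-4-{2-(benzyloxy)-1-[4-(tert-butyldimethylsilyloxy)phenyl]ethenyl}-2-[4-(tert-butyldimethylsilyloxy)phenyl]-4-(trimethylsilyloxy)cyclobut-2-en-1-one | CC(C)(C)[Si](C)(C)Oc1ccc(cc1)C(=COCc1ccccc1)C1(O[Si](C)(C)C)C(OCc2ccccc2)=C(C1=O)c1ccc(O[Si](C)(C)C(C)(C)C)cc1
F2 | step 6 | 2,5-bis(benzyloxy)-3,6-bis[4-(tert-butyldimethylsilyloxy)phenyl]-4-(trimethylsilyloxy)phenol | C[Si](C)(C)Oc1c(-c2ccc(O[Si](C)(C)C(C)(C)C)cc2)c(OCc2ccccc2)c(O)c(-c2ccc(O[Si](C)(C)C(C)(C)C)cc2)c1OCc1ccccc1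
F3 | step 11 | 2,5-dichloro-3,6-bis[4-(tert-butyldimethylsilyloxy)phenyl]-1,4-benzoquinone | O=C1C(Cl)=C(c2ccc(O[Si](C)(C)C(C)(C)C)cc2)C(=O)C(Cl)=C1c1ccc(O[Si](C)(C)C(C)(C)C)cc1
F4 | step 12 | atromentin (2,5-dihydroxy-3,6-bis(4-hydroxyphenyl)-1,4-benzoquinone) | O=C1C(O)=C(c2ccc(O)cc2)C(=O)C(O)=C1c1ccc(O)cc1
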